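**Assumption:** (2S)-pinocembrin (natural enantiomer, CAS 480-39-7), 2-(benzyloxy)benzyl bromide and [4-(benzyloxy)-3-formylphenyl]boronic acid are taken as catalogue compounds. The single C2 stereocentre is therefore bought (chiral pool), not created. The route is designed on paper and has not been run.

## Retrosynthetic overview

1. The target is (2S)-pinocembrin carrying a "dimer" o-hydroxybenzyl chain at C8 and a "trimer" chain at C6. Disconnect both ArCH2–C(A-ring) bonds as o-quinone-methide (o-QM) Friedel–Crafts alkylations.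
2. Order: C8 first with the cheaper dimer salicyl alcohol (regioisomers separated), then C6 with the trimer salicyl alcohol (only one site left).
3. The dimer and trimer salicyl alcohols come from iterative sp3–sp2 Suzuki couplings of O-benzyl-protected 2-alkoxybenzyl bromides with one boronic acid, with CHO → CH2OH → CH2Br for chain extension and hydrogenolysis to unmask the phenols.
4. No ring is built: the chromanone and all benzene rings come from commercial materials.

## Route

**Step 1**
Reactants: 1 2-(benzyloxy)benzyl bromide; 2 [4-(benzyloxy)-3-formylphenyl]boronic acid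
Product: 3 2-(benzyloxy)-5-[2-(benzyloxy)benzyl]benzaldehyde
Conditions: Pd(PPh3)4 (5 mol %), 2 M aq Na2CO3, DME, 80 °C
Reagents that add atoms: none
Why: Suzuki–Miyaura sp3–sp2 coupling of a benzylic bromide with an arylboronic acid gives the diarylmethane with the link fixed para to the OBn; aldehyde and benzyl ethers tolerate the conditions.

**Step 2**
Reactants: 3
Product: 4 {2-(benzyloxy)-5-[2-(benzyloxy)benzyl]phenyl}methanol
Conditions: NaBH4, THF/MeOH, 0 °C
Reagents that add atoms: none (hydride only)
Why: Chemoselective borohydride reduction of the aryl aldehyde to the benzylic alcohol.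

**Step 3**
Reactants: 4
Product: 5 4-(2-hydroxybenzyl)-2-(hydroxymethyl)phenol (dimer salicyl alcohol)
Conditions: H2 (1 atm), 10% Pd/C, EtOAc, rt, stopped at 2 equiv H2 uptake
Reagents that add atoms: none
Why: Hydrogenolysis of the two aryl benzyl ethers under neutral conditions is much faster than C–O cleavage of the salicylic CH2OH; the diarylmethane is inert.

**Step 4**
Reactants: 4
Product: 6 1-(benzyloxy)-4-[2-(benzyloxy)benzyl]-2-(bromomethyl)benzene
Conditions: PBr3 (0.4 equiv), CH2Cl2, 0 °C; used crude
Reagents that add atoms: phosphorus tribromide, BrP(Br)Br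
Why: Standard conversion of a benzylic alcohol to the bromide; the ortho oxygen is benzyl-capped, so no o-QM can form.

**Step 5**
Reactants: 6; 2 [4-(benzyloxy)-3-formylphenyl]boronic acid
Product: 7 2-(benzyloxy)-5-{2-(benzyloxy)-5-[2-(benzyloxy)benzyl]benzyl}benzaldehyde
Conditions: Pd(PPh3)4 (5 mol %), 2 M aq Na2CO3, DME, 80 °C
Reagents that add atoms: none
Why: A second Suzuki–Miyaura sp3–sp2 coupling adds the third ring with the same ortho/para connectivity.

**Step 6**
Reactants: 7
Product: 8 (2-(benzyloxy)-5-{2-(benzyloxy)-5-[2-(benzyloxy)benzyl]benzyl}phenyl)methanol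
Conditions: NaBH4, THF/MeOH, 0 °C
Reagents that add atoms: none (hydride only)
Why: Borohydride reduction of the aldehyde; nothing else is reducible.

**Step 7**
Reactants: 8
Product: 9 4-[2-hydroxy-5-(2-hydroxybenzyl)benzyl]-2-(hydroxymethyl)phenol (trimer salicyl alcohol)
Conditions: H2 (1 atm), 10% Pd/C, EtOAc/EtOH, rt, stopped at 3 equiv H2 uptake
Reagents that add atoms: none
Why: Global O-debenzylation by hydrogenolysis, leaving the salicyl CH2OH intact under neutral conditions.

**Step 8**
Reactants: 10 (2S)-pinocembrin [(2S)-5,7-dihydroxy-2-phenylchroman-4-one] (2 equiv, excess recovered); 5 (slow addition)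
Product: 11 (2S)-5,7-dihydroxy-8-[2-hydroxy-5-(2-hydroxybenzyl)benzyl]-2-phenylchroman-4-one
Conditions: anhydrous ZnCl2 (3 equiv), 1,4-dioxane, 90 °C, N2; chromatography (silica, then RP-HPLC) to remove the 6-regioisomer and recover 10
Reagents that add atoms: none
Why: ZnCl2 dehydrates the salicyl alcohol to an o-quinone methide, which is trapped by the phloroglucinol-type A ring ortho to 7-OH (Friedel–Crafts-type o-QM addition). C2 is not involved, so the (S) configuration of 10 is carried through. The 8- and 6-mono-adducts form together and 11 is the separated 8-isomer (assigned by HMBC from the chelated 5-OH to the remaining C6–H).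

**Step 9**
Reactants: 11; 9 (1.5 equiv, slow addition)
Product: 12 sarmentosumin D, (2S)-5,7-dihydroxy-8-[2-hydroxy-5-(2-hydroxybenzyl)benzyl]-6-{2-hydroxy-5-[2-hydroxy-5-(2-hydroxybenzyl)benzyl]benzyl}-2-phenylchroman-4-one
Conditions: anhydrous ZnCl2 (3 equiv), 1,4-dioxane, 90 °C, N2; Sephadex LH-20 / RP-HPLC; ee checked by chiral HPLC
Reagents that add atoms: none
Why: The same ZnCl2-mediated o-QM Friedel–Crafts alkylation at C6, the only remaining A-ring position and the most nucleophilic carbon in 11. No new stereocentre is formed, and C2 stays (S) provided the pyranone does not ring-open.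

## Compound list

1 | 2-(benzyloxy)benzyl bromide | BrCc1ccccc1OCc1ccccc1 | starting material
2 | [4-(benzyloxy)-3-formylphenyl]boronic acid | O=Cc1cc(B(O)O)ccc1OCc1ccccc1 | starting material
3 | 2-(benzyloxy)-5-[2-(benzyloxy)benzyl]benzaldehyde | O=Cc1cc(Cc2ccccc2OCc2ccccc2)ccc1OCc1ccccc1 | intermediate
4 | {2-(benzyloxy)-5-[2-(benzyloxy)benzyl]phenyl}methanol | OCc1cc(Cc2ccccc2OCc2ccccc2)ccc1OCc1ccccc1 | intermediate
5 | 4-(2-hydroxybenzyl)-2-(hydroxymethyl)phenol | OCc1cc(Cc2ccccc2O)ccc1O | intermediate
6 | 1-(benzyloxy)-4-[2-(benzyloxy)benzyl]-2-(bromomethyl)benzene | BrCc1cc(Cc2ccccc2OCc2ccccc2)ccc1OCc1ccccc1 | intermediate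
7 | 2-(benzyloxy)-5-{2-(benzyloxy)-5-[2-(benzyloxy)benzyl]benzyl}benzaldehyde | O=Cc1cc(Cc2cc(Cc3ccccc3OCc3ccccc3)ccc2OCc2ccccc2)ccc1OCc1ccccc1 | intermediate
8 | (2-(benzyloxy)-5-{2-(benzyloxy)-5-[2-(benzyloxy)benzyl]benzyl}phenyl)methanol | OCc1cc(Cc2cc(Cc3ccccc3OCc3ccccc3)ccc2OCc2ccccc2)ccc1OCc1ccccc1 | intermediate
9 | 4-[2-hydroxy-5-(2-hydroxybenzyl)benzyl]-2-(hydroxymethyl)phenol | OCc1cc(Cc2cc(Cc3ccccc3O)ccc2O)ccc1O | intermediate
10 | (2S)-pinocembrin, (2S)-5,7-dihydroxy-2-phenylchroman-4-one | O=C1C[C@@H](c2ccccc2)Oc2cc(O)cc(O)c21 | starting material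
11 | (2S)-5,7-dihydroxy-8-[2-hydroxy-5-(2-hydroxybenzyl)benzyl]-2-phenylchroman-4-one | O=C1C[C@@H](c2ccccc2)Oc2c(Cc3cc(Cc4ccccc4O)ccc3O)c(O)cc(O)c21 | intermediate
12 | sarmentosumin D | O=C1C[C@@H](c2ccccc2)Oc2c(Cc3cc(Cc4ccccc4O)ccc3O)c(O)c(Cc3cc(Cc4cc(Cc5ccccc5O)ccc4O)ccc3O)c(O)c21 | target

## Summary

Total steps: 9.
Longest linear sequence: 7 steps (1 → 3 → 4 → 6 → 7 → 8 → 9 → 12, i.e. steps 1, 2, 4, 5, 6, 7, 9).

Three steps most likely to fail:

1. **Step 8 (C8 versus C6 selectivity and over-alkylation).** The selectivity is not predictable with confidence, and the wrong isomer cannot be recycled. Fallback: make site selection substrate-controlled. Selectively silylate the non-chelated 7-OH of 10 (TIPS), so only the chelated 5-OH directs attack to its ortho position (C6). Install the trimer 9 there first, desilylate under buffered conditions, then add the dimer 5 at the remaining C8.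

2. **Step 9 (hot Lewis acid on a precious, crowded substrate).** The risks are oligomerisation of 9 and ring-opening of the flavanone to the chalcone, which would erode ee and scramble C6/C8. Fallback: move the stereocentre to the end. Run both benzylations on achiral 5,7-dihydroxychromone, which cannot epimerise, then install the phenyl group by Pd(II)/t-BuPyOx-catalysed asymmetric conjugate addition of PhB(OH)2, using the ligand enantiomer that gives (2S).

3. **Step 7 (and step 3): hydrogenolysis over-reducing the salicylic CH2OH to CH3.** Fallback: change the handle to the ester oxidation level. Use the 4-(benzyloxy)-3-(methoxycarbonyl)phenylboronate in the couplings, debenzylate at the methyl salicylate stage (inert to H2/Pd), and generate the salicyl alcohol last by LiAlH4 reduction.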